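## The problem

Target 18 is a hexasubstituted benzene (ring A) with four methoxy groups and, para to each other, two different indol-3-yl groups: a 5-hydroxyindole (pyrrole ring B, benzo ring C) and a 6-(3-methylbut-2-enyl)indole (pyrrole ring D, benzo ring E). It has no stereocentre and no stereodefined alkene, so nothing has to be controlled or relayed; the task is connectivity, desymmetrisation and chemoselectivity. Each ring A–C3 bond is flanked by two methoxy groups, so any metal-catalysed C–C coupling at ring A works against di-ortho substitution. The two halves differ only at remote positions (oxygen at C5 of ring C, prenyl at C6 of ring E), which makes a symmetric core hard to address one side at a time. The prenyl alkene will not tolerate strong acid, electrophilic halogen or hydrogenation, and the free N–H indoles, above all the 5-hydroxyindole, are electron-rich and easily oxidised. The single phenol must be freed beside four aryl methyl ethers that stay, which rules out demethylation and calls for a fluoride-labile group. The enabling feature is that in each indole N1 is bonded only to C2 (a CH) and C7a while C3 carries ring A: without N1, what remains is a 1,1-diarylethene whose terminal carbon (C2) and ortho aryl carbon (C7a) can both carry bromine, a skeleton two diaryl ketones away from simple arenes.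

## Retrosynthesis

**18 to 17.** The O–Si bond and the two N–CO2tBu bonds are cut last. The free 5-hydroxyindole is the most oxidisable form of the molecule, so it should exist only at the end. One fluoride operation can remove all three groups, and no acid touches the prenyl alkene.

**17 to 14 and 15.** The bond between C6 of ring E and the prenyl CH2 is cut, leaving the 6-chloro compound 14 and prenyl bromide 15, used as its zinc reagent 16. Carrying the alkene through oxidation, ylide and hot palladium steps would be avoidable risk. A chlorine at C6 is inert in every earlier step and is the only carbon–halogen bond left after the cyclisation. A boron-based prenylation under aqueous base is the obvious neighbour; the zinc variant is preferred because it runs without base or water, so Boc and silyl groups are safe, and because coupling at the unsubstituted allyl terminus is the rule for the chosen catalyst. The forward step must form the bond at CH2, not at the tertiary carbon.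

**14 to 11 and two molecules of 12.** N1–C2 and N1–C7a are cut in rings B and D, four C–N bonds in all, with nitrogen supplied by tert-butyl carbamate 12. The neighbouring cuts are the ring A–C3 bonds (two biaryl couplings at a di-ortho-methoxy carbon) or C3–C3a (alkyne insertion next to the same hindered ring). Both put a metal-mediated C–C bond formation at ring A; this cut puts none there. The precursor 11 is open at both ends, carries only halogens and ethers, and has all its C–C bonds in place. The forward reaction must take the four bromides before the chloride and must deliver nitrogen cis to the bromoarene whatever the alkene geometry.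

**11 to 10.** Both C=C bonds (the future C2=C3 of each indole) are cut by a Wittig disconnection to the diketone 10. Each carbonyl carbon becomes C3. The step need not control geometry, because the key step is expected to converge.

**10 to 9, then to 6 and 7, then to 4 and 2.** The two bonds between ring A and the carbonyl carbons are cut, with ring A as the nucleophile both times. Diiodide 4 is exchanged once to the arylmagnesium 5 and added to aldehyde 2, giving carbinol 6. A second exchange gives 8, which adds to aldehyde 7, giving diol 9, and one oxidation then makes both ketones. The opposite polarity, ortho-bromoaryl magnesium reagents adding to a ring A dialdehyde, would need a mono-protected dialdehyde, several more steps and elimination-prone Grignard reagents. Here both electrophiles are purchasable ortho-bromobenzaldehydes and the order of addition desymmetrises ring A without a protecting group. The silyloxy ring goes on first, so the bromide that must sit through the second exchange is the electron-rich, slowly exchanging one. Iodide must exchange before bromide.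

**4 to 3 and 2 to 1.** The two C–I bonds of 4 come from electrophilic iodination of the only two C–H positions of 1,2,4,5-tetramethoxybenzene 3. The silyl ether 2 comes from 2-bromo-5-hydroxybenzaldehyde 1. Triisopropylsilyl is chosen because it survives organomagnesium reagents, oxidation, ylide and carbonate base and leaves with fluoride.

## Roads not taken

Alternative 1: The cut is at C3–C3a and N1–C2 of ring D (and, one stage earlier, of ring B). The forward key step is a Larock annulation: Pd[P(t-Bu)3]2 (zerovalent palladium) and an amine base join 2-bromo-5-(3-methylbut-2-enyl)aniline A2 to the aryl(trimethylsilyl)alkyne A3. This gives the 2,2'-bis(trimethylsilyl) O-silyl compound A1, which is then desilylated at both C2 positions and at oxygen.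
- Merits: the prenyl group arrives inside A2, so no late allyl coupling with its linear-or-branched question is needed; silicon places ring A on C3; N–H indoles form directly.
- Weak points: the alkyne that must insert into the aryl–palladium bond has a trimethylsilyl group on one carbon and a di-ortho-methoxyaryl group on the other. Insertion should be slow and the size difference that steers regiochemistry is small. Two different bromoanilines must be made, ring A must carry two alkynes addressed in turn, and removing two C2–Si bonds normally calls for protic acid, which endangers the prenyl alkene.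
- Comparison: alternative 1 is better in needing no separate prenyl coupling and no nitrogen protecting group. The chosen plan sets against this that every bond to ring A is made by an uncatalysed carbonyl addition, less sensitive to di-ortho substitution than a migratory insertion, that both indoles close in one step, and that all arenes are bought.

Alternative 2: The cut is at C3a–C7a and C4–C5, so ring C is built last from a furan. In the forward key step the N-Boc-2-aminofuran A5, tethered through N–CH2–C(OH)(aryl) to a terminal alkyne, is heated to about 180 °C in o-dichlorobenzene. An intramolecular Diels–Alder reaction is followed by opening of the oxygen bridge and dehydration of the tertiary carbinol, giving the N-Boc hydroxyindole A4.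
- Merits: the bridging oxygen becomes the C5 hydroxyl, so its position is fixed by mechanism and needs no protecting group; the key step uses no metal.
- Weak points: it solves only one indole, so rings D and E with the prenyl group must be made by another method and then survive 180 °C, a temperature at which N-Boc groups begin to fall off. A5 needs a fully substituted propargylic carbinol directly on di-ortho-substituted ring A and a sensitive 2-aminofuran. The sequence is long and linear.
- Comparison: alternative 2 places the phenol better. The chosen plan answers with symmetry, both heterocycles in one operation, and a much shorter path to the cyclisation precursor.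

Alternative 3: Only the two N1–C2 bonds are cut, with nitrogen already present as nitro groups. In the forward key step Pd(OAc)2 with 1,10-phenanthroline under carbon monoxide in hot DMF deoxygenates both nitro groups of the bis[1-(2-nitroaryl)ethenyl]arene A7. Each nitrogen closes onto the terminal alkene carbon, giving the O-silyl target A6.
- Merits: no external nitrogen source and no nitrogen protecting group; the alkene is a terminal methylene, so no geometric question arises; the prenyl group is already in place and one desilylation finishes the synthesis. The endgame is shorter than the chosen one and the key step forms two bonds, not four.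
- Weak points: nitro groups do not tolerate the arylmagnesium chemistry that makes the diaryl ketone route short, so A7 would need cross-couplings at hindered ring A. The prenyl alkene must pass through a hot, reducing palladium and carbon monoxide medium in the presence of nitroso-type intermediates, where double-bond migration and ene-type reactions are possible. The C–N closure needs the nitroarene and the alkene near coplanarity, which the di-ortho-methoxy ring A resists.
- Comparison: if A7 were as accessible as 11, alternative 3 would be the shorter and arguably better route. The chosen plan sets against it a precursor assembled from purchasable halogenated aldehydes by carbonyl additions, halogen handles that tolerate all of that chemistry, and a prenyl group that enters only after the hot palladium step.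

Key step: step 7

Remark on the chemistry: the Wittig step cannot fix the alkene geometry, so 11 is taken forward as the mixture of E/Z isomers at both alkenes (the Z,Z isomer, bromine cis to the bromoarene, is drawn). Carbinol 6 is racemic and diol 9 a diastereomer mixture; both carbinol centres are erased in step 5. Compounds 1, 3, 7, 12 and 15 are assumed to be purchased.

## Route

Step 1
Reactants: 1 2-bromo-5-hydroxybenzaldehyde
Product: 2 2-bromo-5-[(triisopropylsilyl)oxy]benzaldehyde
Conditions: TIPSCl, imidazole, DMF, 0 °C to rt
Reagents that add atoms: chlorotriisopropylsilane, CC(C)[Si](Cl)(C(C)C)C(C)C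
Why: Imidazole-promoted silylation of a phenol; the hindered silyl ether should survive arylmagnesium reagents, periodinane oxidation, ylide and carbonate base and is later removed by fluoride.

Step 2
Reactants: 3 1,2,4,5-tetramethoxybenzene
Product: 4 1,4-diiodo-2,3,5,6-tetramethoxybenzene
Conditions: NIS (2.4 equiv), TFA (0.3 equiv), MeCN, rt to 50 °C, dark
Reagents that add atoms: N-iodosuccinimide, O=C1CCC(=O)N1I
Why: Acid-activated electrophilic aromatic iodination of a methoxyarene; the two free positions are the only C–H sites and each is activated by two ortho methoxy groups, so no regiochemical question arises.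

Step 3
Reactants: 4 1,4-diiodo-2,3,5,6-tetramethoxybenzene; 2 2-bromo-5-[(triisopropylsilyl)oxy]benzaldehyde
Product: 6 rac-(2-bromo-5-[(triisopropylsilyl)oxy]phenyl)(4-iodo-2,3,5,6-tetramethoxyphenyl)methanol, via 4-iodo-2,3,5,6-tetramethoxyphenylmagnesium chloride 5 (not isolated)
Conditions: iPrMgCl·LiCl (1.05 equiv), THF, −20 to 0 °C; then 2, −20 °C to rt; aq NH4Cl
Reagents that add atoms: none
Why: Iodine–magnesium exchange should stop after one iodide because the arylmagnesium ring is deactivated toward a second exchange; Grignard addition to the aldehyde then forms the first ring A–carbon bond, and the new carbinol centre is racemic and is removed in step 5.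

Step 4
Reactants: 6 rac-(2-bromo-5-[(triisopropylsilyl)oxy]phenyl)(4-iodo-2,3,5,6-tetramethoxyphenyl)methanol; 7 2-bromo-4-chlorobenzaldehyde
Product: 9 [4-[(2-bromo-4-chlorophenyl)(hydroxy)methyl]-2,3,5,6-tetramethoxyphenyl](2-bromo-5-[(triisopropylsilyl)oxy]phenyl)methanol (mixture of the two racemic diastereomers), via ring A arylmagnesium chloride of the chloromagnesium alkoxide 8 (not isolated)
Conditions: iPrMgCl·LiCl (2.2 equiv), THF, −20 to 0 °C; then 7 (1.3 equiv), −20 °C to rt; aq NH4Cl
Reagents that add atoms: none
Why: The first equivalent deprotonates the carbinol, the second performs iodine–magnesium exchange at ring A, which should be far faster than exchange of the electron-rich aryl bromide; Grignard addition to 7 gives the diol without stereocontrol, which is irrelevant because both centres are oxidised next.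

Step 5
Reactants: 9 [4-[(2-bromo-4-chlorophenyl)(hydroxy)methyl]-2,3,5,6-tetramethoxyphenyl](2-bromo-5-[(triisopropylsilyl)oxy]phenyl)methanol
Product: 10 (2-bromo-4-chlorophenyl)[4-(2-bromo-5-[(triisopropylsilyl)oxy]benzoyl)-2,3,5,6-tetramethoxyphenyl]methanone
Conditions: Dess–Martin periodinane (3 equiv), NaHCO3, CH2Cl2, rt
Reagents that add atoms: none
Why: Dess–Martin oxidation of two doubly benzylic secondary alcohols to diaryl ketones under buffered, non-acidic conditions that leave the silyl ether and the halides alone.

Step 6
Reactants: 10 (2-bromo-4-chlorophenyl)[4-(2-bromo-5-[(triisopropylsilyl)oxy]benzoyl)-2,3,5,6-tetramethoxyphenyl]methanone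
Product: 11 1-[2-bromo-1-(2-bromo-5-[(triisopropylsilyl)oxy]phenyl)ethenyl]-4-[2-bromo-1-(2-bromo-4-chlorophenyl)ethenyl]-2,3,5,6-tetramethoxybenzene (E/Z mixture at both alkenes; Z,Z isomer drawn)
Conditions: Ph3P(CH2Br)Br (6 equiv), KOtBu (5.8 equiv), THF, −78 °C; then 10, −78 °C to rt
Reagents that add atoms: (bromomethyl)triphenylphosphonium bromide, BrC[P+](c1ccccc1)(c1ccccc1)c1ccccc1.[Br-]
Why: Wittig bromomethylenation of diaryl ketones to 2-bromo-1,1-diarylethenes; the base is kept just below the phosphonium salt so that no free alkoxide remains to attack the silyl ether or the bromoalkene, and the geometry is left uncontrolled on purpose.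

Step 7
Reactants: 11 1-[2-bromo-1-(2-bromo-5-[(triisopropylsilyl)oxy]phenyl)ethenyl]-4-[2-bromo-1-(2-bromo-4-chlorophenyl)ethenyl]-2,3,5,6-tetramethoxybenzene; 12 tert-butyl carbamate
Product: 14 tert-butyl 3-{4-[1-(tert-butoxycarbonyl)-6-chloro-1H-indol-3-yl]-2,3,5,6-tetramethoxyphenyl}-5-[(triisopropylsilyl)oxy]-1H-indole-1-carboxylate, via bis(enecarbamate) 13 (not isolated)
Conditions: 12 (2.6 equiv), Pd2(dba)3 (5 mol %), Xantphos (12 mol %), Cs2CO3 (6 equiv), toluene, 100 °C
Reagents that add atoms: none
Why: On each arm zerovalent palladium–Xantphos should insert first into the alkenyl C–Br bond, the carbamate binds and is deprotonated by Cs2CO3, and C–N reductive elimination gives the enecarbamate (both arms: 13); a second oxidative addition at the neighbouring aryl C–Br bond, binding of the carbamate nitrogen and reductive elimination then form N1–C7a. The closest known reaction type is the tandem palladium-catalysed alkenyl and aryl C–N coupling of 2-(2-haloalkenyl)aryl halides with carbamates to N-acyl indoles, a double Buchwald–Hartwig-type amidation. Rings B and D each close by intramolecular aryl amidation, that is by C–N reductive elimination from a six-membered azapalladacycle in which N1 and C7a are both bound to divalent palladium, which delivers the five-membered pyrrole ring. No stereocentre is formed. Bromide must react before chloride, which the bisphosphine catalyst secures because it does not activate an unactivated aryl C–Cl bond at this temperature. Nitrogen must sit cis to the bromoarene, which the substrate secures: the deprotonated β,β-diaryl enecarbamate is a 1-azaallyl anion (and the neutral form can tautomerise to the N-Boc imine), so rotation about C2–C3 should funnel every geometric isomer of 11 into the cyclisable form. Cs2CO3 is too weak to deprotonate the bromoalkene C–H, so Fritsch–Buttenberg–Wiechell rearrangement to diarylalkynes is not expected, and the silyl ether should be safe in anhydrous toluene.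

Step 8
Reactants: 14 tert-butyl 3-{4-[1-(tert-butoxycarbonyl)-6-chloro-1H-indol-3-yl]-2,3,5,6-tetramethoxyphenyl}-5-[(triisopropylsilyl)oxy]-1H-indole-1-carboxylate; 15 1-bromo-3-methylbut-2-ene (prenyl bromide)
Product: 17 tert-butyl 3-{4-[1-(tert-butoxycarbonyl)-6-(3-methylbut-2-en-1-yl)-1H-indol-3-yl]-2,3,5,6-tetramethoxyphenyl}-5-[(triisopropylsilyl)oxy]-1H-indole-1-carboxylate, via 3-methylbut-2-enylzinc bromide 16 (not isolated)
Conditions: 15, Zn dust, LiCl, THF, 0 °C to rt; then 14, Pd(OAc)2 (4 mol %), CPhos (8 mol %), THF, rt to 50 °C
Reagents that add atoms: none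
Why: Zinc insertion into the allylic bromide gives 16, and Negishi coupling at the C6 chloride, now the only carbon–halogen bond, with a palladium–dialkylbiarylphosphine catalyst is known to couple 3,3-disubstituted allylzinc halides at the unsubstituted terminus; the neutral, anhydrous medium leaves the Boc groups and the silyl ether in place.

Step 9
Reactants: 17 tert-butyl 3-{4-[1-(tert-butoxycarbonyl)-6-(3-methylbut-2-en-1-yl)-1H-indol-3-yl]-2,3,5,6-tetramethoxyphenyl}-5-[(triisopropylsilyl)oxy]-1H-indole-1-carboxylate
Product: 18 3-{2,3,5,6-tetramethoxy-4-[6-(3-methylbut-2-en-1-yl)-1H-indol-3-yl]phenyl}-1H-indol-5-ol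
Conditions: TBAF (6 equiv), THF, rt then 65 °C, argon; aq NH4Cl
Reagents that add atoms: none
Why: Fluoride cleaves the aryl silyl ether at room temperature and, on heating, removes the N-Boc groups of indoles by attack at the carbamate carbonyl with the indolide as leaving group (fluoride-mediated deprotection of N-Boc azoles); no acid or oxidant is present, so the prenyl alkene and the electron-rich indoles should be untouched.

## Compound list

1 | 2-bromo-5-hydroxybenzaldehyde | O=Cc1cc(O)ccc1Br | starting material
2 | 2-bromo-5-[(triisopropylsilyl)oxy]benzaldehyde | O=Cc1cc(O[Si](C(C)C)(C(C)C)C(C)C)ccc1Br | intermediate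
3 | 1,2,4,5-tetramethoxybenzene | COc1cc(OC)c(OC)cc1OC | starting material
4 | 1,4-diiodo-2,3,5,6-tetramethoxybenzene | COc1c(OC)c(I)c(OC)c(OC)c1I | intermediate
5 | 4-iodo-2,3,5,6-tetramethoxyphenylmagnesium chloride (LiCl complex, not isolated) | COc1c(OC)c([Mg]Cl)c(OC)c(OC)c1I | intermediate
6 | rac-(2-bromo-5-[(triisopropylsilyl)oxy]phenyl)(4-iodo-2,3,5,6-tetramethoxyphenyl)methanol (racemic) | COc1c(OC)c(C(O)c2cc(O[Si](C(C)C)(C(C)C)C(C)C)ccc2Br)c(OC)c(OC)c1I | intermediate
7 | 2-bromo-4-chlorobenzaldehyde | O=Cc1ccc(Cl)cc1Br | starting material
8 | chloromagnesium alkoxide of 6 with iodine exchanged for MgCl (not isolated) | COc1c(OC)c([Mg]Cl)c(OC)c(OC)c1C(O[Mg]Cl)c1cc(O[Si](C(C)C)(C(C)C)C(C)C)ccc1Br | intermediate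
9 | [4-[(2-bromo-4-chlorophenyl)(hydroxy)methyl]-2,3,5,6-tetramethoxyphenyl](2-bromo-5-[(triisopropylsilyl)oxy]phenyl)methanol (mixture of both racemic diastereomers) | COc1c(OC)c(C(O)c2cc(O[Si](C(C)C)(C(C)C)C(C)C)ccc2Br)c(OC)c(OC)c1C(O)c1ccc(Cl)cc1Br | intermediate
10 | (2-bromo-4-chlorophenyl)[4-(2-bromo-5-[(triisopropylsilyl)oxy]benzoyl)-2,3,5,6-tetramethoxyphenyl]methanone | COc1c(OC)c(C(=O)c2cc(O[Si](C(C)C)(C(C)C)C(C)C)ccc2Br)c(OC)c(OC)c1C(=O)c1ccc(Cl)cc1Br | intermediate
11 | 1-[2-bromo-1-(2-bromo-5-[(triisopropylsilyl)oxy]phenyl)ethenyl]-4-[2-bromo-1-(2-bromo-4-chlorophenyl)ethenyl]-2,3,5,6-tetramethoxybenzene (E/Z mixture at both alkenes; Z,Z isomer drawn) | COc1c(OC)c(/C(=C/Br)c2cc(O[Si](C(C)C)(C(C)C)C(C)C)ccc2Br)c(OC)c(OC)c1/C(=C/Br)c1ccc(Cl)cc1Br | intermediate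
12 | tert-butyl carbamate | NC(=O)OC(C)(C)C | starting material
13 | bis(enecarbamate): both alkenyl bromines of 11 replaced by NHBoc (not isolated; geometry mobile, cyclisable Z,Z form drawn) | COc1c(OC)c(/C(=C/NC(=O)OC(C)(C)C)c2cc(O[Si](C(C)C)(C(C)C)C(C)C)ccc2Br)c(OC)c(OC)c1/C(=C/NC(=O)OC(C)(C)C)c1ccc(Cl)cc1Br | intermediate
14 | tert-butyl 3-{4-[1-(tert-butoxycarbonyl)-6-chloro-1H-indol-3-yl]-2,3,5,6-tetramethoxyphenyl}-5-[(triisopropylsilyl)oxy]-1H-indole-1-carboxylate | COc1c(OC)c(-c2cn(C(=O)OC(C)(C)C)c3ccc(O[Si](C(C)C)(C(C)C)C(C)C)cc23)c(OC)c(OC)c1-c1cn(C(=O)OC(C)(C)C)c2cc(Cl)ccc12 | intermediate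
15 | 1-bromo-3-methylbut-2-ene (prenyl bromide) | CC(C)=CCBr | starting material
16 | 3-methylbut-2-enylzinc bromide (not isolated) | CC(C)=CC[Zn]Br | intermediate
17 | tert-butyl 3-{4-[1-(tert-butoxycarbonyl)-6-(3-methylbut-2-en-1-yl)-1H-indol-3-yl]-2,3,5,6-tetramethoxyphenyl}-5-[(triisopropylsilyl)oxy]-1H-indole-1-carboxylate | COc1c(OC)c(-c2cn(C(=O)OC(C)(C)C)c3ccc(O[Si](C(C)C)(C(C)C)C(C)C)cc23)c(OC)c(OC)c1-c1cn(C(=O)OC(C)(C)C)c2cc(CC=C(C)C)ccc12 | intermediate
18 | 3-{2,3,5,6-tetramethoxy-4-[6-(3-methylbut-2-en-1-yl)-1H-indol-3-yl]phenyl}-1H-indol-5-ol | COc1c(OC)c(-c2c[nH]c3ccc(O)cc23)c(OC)c(OC)c1-c1c[nH]c2cc(CC=C(C)C)ccc12 | target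

## Step count and least certain steps

Total: 9 steps. Longest linear sequence: 8 steps (3 to 18 through steps 2 to 9); step 1 is a one-step side branch.

**Step 7 (key step).** The most likely failure is incomplete geometric funnelling. Arms in which nitrogen ends up trans to the bromoarene may stall as open enecarbamates, or aryl amidation may occur first on an arm whose alkenyl bromide points away, after which that arm cannot close. With four couplings on one molecule any such loss multiplies. The fallback sets out from 10 and returns at 14. Wittig methoxymethylenation of 10 (ylide from (methoxymethyl)triphenylphosphonium chloride and KOtBu) gives the bis(methyl enol ether) F1, whose geometry is irrelevant. Double aryl amidation of its two C–Br bonds with 12 under the same Pd2(dba)3, Xantphos and Cs2CO3 conditions gives the bis(N-Boc-anilide) F2, so N1–C7a is still made by C–N coupling from the separate nitrogen. Catalytic pyridinium p-toluenesulfonate in warm toluene then ionises each enol ether; the carbamate nitrogen adds to C2, methanol is lost, and 14 results.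

**Step 6.** The most likely failure is slow addition of the ylide to carbonyl carbons shielded by three ortho substituents, in competition with thermal decay of the ylide on warming and base-induced loss of HBr from the product. The fallback sets out from 10 and returns at 11. Methylenation with the Tebbe reagent Cp2Ti(μ-Cl)(μ-CH2)AlMe2, which is much less sensitive to hindrance, gives the bis(1-arylethenyl)arene F3. Pyridinium tribromide adds across both alkenes to the tetrabromide F4, which is not isolated; DBU in the same flask removes HBr from each arm and gives 11 as an isomer mixture.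

**Step 4.** The most likely failure is erosion of halogen selectivity: the magnesium alkoxide next to the bromoarene can steer the exchange reagent to the C–Br bond, while the iodide on the very electron-rich ring A exchanges slowly. The fallback sets out from 6 and returns at 10. Oxidation of 6 with Dess–Martin periodinane gives the iodo ketone F5. With the alkoxide gone and an aroyl group para to iodine accelerating the exchange, iPrMgCl·LiCl at −40 °C followed by 7 gives the hydroxy ketone F6; the tri-ortho-substituted ketone is expected to be inert to the magnesium reagents at that temperature. A second Dess–Martin oxidation gives 10.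

**Step 8.** The most likely failures are sluggish oxidative addition into the C6–Cl bond, homocoupling during formation of the allylzinc reagent, and some bond formation at the tertiary allyl terminus. The fallback sets out from 14 and returns at 17. Suzuki–Miyaura coupling of 14 with allylboronic acid pinacol ester (Pd(OAc)2, SPhos, K3PO4, THF–water), where the allyl group poses no regiochemical question, gives the 6-allyl compound F7. Cross-metathesis with excess 2-methylbut-2-ene and the second-generation Grubbs catalyst (H2IMes)(PCy3)Cl2Ru=CHPh then gives 17.

**Step 2.** The most likely failure is one-electron oxidation of the electron-rich arene (oxidative demethylation toward a quinone) competing with the slower second iodination. The fallback sets out from 3 and returns at 4. Bromination with Br2 in CH2Cl2 gives the dibromide F8, and copper-catalysed aromatic Finkelstein exchange (CuI, N,N'-dimethylethylenediamine, NaI, dioxane, 110 °C) converts it into 4.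

## Further compounds

F1 | step 7 | 1-[1-(2-bromo-5-[(triisopropylsilyl)oxy]phenyl)-2-methoxyethenyl]-4-[1-(2-bromo-4-chlorophenyl)-2-methoxyethenyl]-2,3,5,6-tetramethoxybenzene (E/Z mixture) | COc1c(OC)c(C(=COC)c2cc(O[Si](C(C)C)(C(C)C)C(C)C)ccc2Br)c(OC)c(OC)c1C(=COC)c1ccc(Cl)cc1Br
F2 | step 7 | bis(N-Boc-anilide): both aryl bromines of F1 replaced by NHBoc (E/Z mixture) | COc1c(OC)c(C(=COC)c2cc(O[Si](C(C)C)(C(C)C)C(C)C)ccc2NC(=O)OC(C)(C)C)c(OC)c(OC)c1C(=COC)c1ccc(Cl)cc1NC(=O)OC(C)(C)C
F3 | step 6 | 1-[1-(2-bromo-5-[(triisopropylsilyl)oxy]phenyl)ethenyl]-4-[1-(2-bromo-4-chlorophenyl)ethenyl]-2,3,5,6-tetramethoxybenzene | COc1c(OC)c(C(=C)c2cc(O[Si](C(C)C)(C(C)C)C(C)C)ccc2Br)c(OC)c(OC)c1C(=C)c1ccc(Cl)cc1Br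
F4 | step 6 | 1-[1,2-dibromo-1-(2-bromo-5-[(triisopropylsilyl)oxy]phenyl)ethyl]-4-[1,2-dibromo-1-(2-bromo-4-chlorophenyl)ethyl]-2,3,5,6-tetramethoxybenzene (diastereomer mixture, not isolated) | COc1c(OC)c(C(Br)(CBr)c2cc(O[Si](C(C)C)(C(C)C)C(C)C)ccc2Br)c(OC)c(OC)c1C(Br)(CBr)c1ccc(Cl)cc1Br
F5 | step 4 | (2-bromo-5-[(triisopropylsilyl)oxy]phenyl)(4-iodo-2,3,5,6-tetramethoxyphenyl)methanone | COc1c(OC)c(C(=O)c2cc(O[Si](C(C)C)(C(C)C)C(C)C)ccc2Br)c(OC)c(OC)c1I
F6 | step 4 | rac-[4-[(2-bromo-4-chlorophenyl)(hydroxy)methyl]-2,3,5,6-tetramethoxyphenyl](2-bromo-5-[(triisopropylsilyl)oxy]phenyl)methanone | COc1c(OC)c(C(=O)c2cc(O[Si](C(C)C)(C(C)C)C(C)C)ccc2Br)c(OC)c(OC)c1C(O)c1ccc(Cl)cc1Br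
F7 | step 8 | tert-butyl 3-{4-[6-allyl-1-(tert-butoxycarbonyl)-1H-indol-3-yl]-2,3,5,6-tetramethoxyphenyl}-5-[(triisopropylsilyl)oxy]-1H-indole-1-carboxylate | COc1c(OC)c(-c2cn(C(=O)OC(C)(C)C)c3ccc(O[Si](C(C)C)(C(C)C)C(C)C)cc23)c(OC)c(OC)c1-c1cn(C(=O)OC(C)(C)C)c2cc(CC=C)ccc12
F8 | step 2 | 1,4-dibromo-2,3,5,6-tetramethoxybenzene | COc1c(OC)c(Br)c(OC)c(OC)c1Br
A1 | alternative 1 | 2,2'-bis(trimethylsilyl) O-triisopropylsilyl target | COc1c(OC)c(-c2c([Si](C)(C)C)[nH]c3cc(CC=C(C)C)ccc23)c(OC)c(OC)c1-c1c([Si](C)(C)C)[nH]c2ccc(O[Si](C(C)C)(C(C)C)C(C)C)cc12
A2 | alternative 1 | 2-bromo-5-(3-methylbut-2-enyl)aniline | Nc1cc(CC=C(C)C)ccc1Br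
A3 | alternative 1 | 3-{2,3,5,6-tetramethoxy-4-[(trimethylsilyl)ethynyl]phenyl}-2-(trimethylsilyl)-5-[(triisopropylsilyl)oxy]-1H-indole | COc1c(OC)c(C#C[Si](C)(C)C)c(OC)c(OC)c1-c1c([Si](C)(C)C)[nH]c2ccc(O[Si](C(C)C)(C(C)C)C(C)C)cc12
A4 | alternative 2 | N-Boc (hydroxyindole), N-triisopropylsilyl (prenylindole) target | COc1c(OC)c(-c2cn(C(=O)OC(C)(C)C)c3ccc(O)cc23)c(OC)c(OC)c1-c1cn([Si](C(C)C)(C(C)C)C(C)C)c2cc(CC=C(C)C)ccc12
A5 | alternative 2 | racemic tert-butyl furan-2-yl(2-hydroxy-2-aryl-but-3-ynyl)carbamate, aryl = 2,3,5,6-tetramethoxy-4-[6-prenyl-1-(triisopropylsilyl)indol-3-yl]phenyl | COc1c(OC)c(C(O)(C#C)CN(C(=O)OC(C)(C)C)c2ccco2)c(OC)c(OC)c1-c1cn([Si](C(C)C)(C(C)C)C(C)C)c2cc(CC=C(C)C)ccc12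
A6 | alternative 3 | target O-triisopropylsilyl ether | COc1c(OC)c(-c2c[nH]c3ccc(O[Si](C(C)C)(C(C)C)C(C)C)cc23)c(OC)c(OC)c1-c1c[nH]c2cc(CC=C(C)C)ccc12
A7 | alternative 3 | 1-[1-(2-nitro-5-[(triisopropylsilyl)oxy]phenyl)ethenyl]-4-[1-(2-nitro-4-(3-methylbut-2-enyl)phenyl)ethenyl]-2,3,5,6-tetramethoxybenzene | COc1c(OC)c(C(=C)c2cc(O[Si](C(C)C)(C(C)C)C(C)C)ccc2[N+](=O)[O-])c(OC)c(OC)c1C(=C)c1ccc(CC=C(C)C)cc1[N+](=O)[O-]
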